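(Readings and results were generated by integration from invented constants, noise included.)

I had 3 questions on the flask, and I took them to one number: the fraction of the charge that the protic impurity can quench as limiting reagent of that step, which I called the impurity equivalents, 0.0500.

all flasks: starting material 0.12 M (fed, over 1.0 h)
- theta: protic impurity 6 mM; the very flask that is asked about, followed so far
- delta: protic impurity 4 mM; run made earlier
- flask: protic impurity 6.00 mM; time 15 d

| run | time / d | starting material / % | isomer of the product / % | target / % |
|---|---|---|---|---|
| theta | 0.500 | 30 | 37 | 24 |
| theta | 0.833 | 23 | 53 | 19 |
| theta | 1.25 | 19 | 64 | 15 |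
| theta | 2.00 | 12 | 79 | 7 |
| theta | 4.00 | 1 | 92 | 2 |
| theta | 6.00 | 3 | 89 | 1 |
| delta | 0.417 | 33 | 33 | 27 |
| delta | 1.25 | 16 | 62 | 14 |
| delta | 2.00 | 10 | 81 | 7 |
| delta | 3.00 | 6 | 86 | 5 |
| delta | 5.00 | 2 | 92 | 1 |
| delta | 6.00 | 2 | 94 | 0 |

(standard deviation of a reading: 1.5 percentage points)

- the state of affairs at 15 d: stopped, and by what, or still going (forward and back rates have come level / it is still moving)
- how much of the starting material has reacted by 15 d
- how much isomer of the product there is at 15 d, in percent of the starting material charged

- percentages count the starting material that a species holds: one idle adduct or homo dimer counts as two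
- target is meant together with its idle adduct
- the numbers in the tables scatter with a standard deviation of 1.5 percentage points
- reactions considered so far: starting material + protic impurity -> quenched substrate; starting material <-> target; starting material + target <-> idle adduct; starting material <-> isomer of the product; 2 starting material -> homo dimer
- in an amount of target, one idle adduct counts as one target
- the reaction counts as stopped when no species that holds the starting material changes by six tenths of a point or more over the second half of the time

If the impurity spent its whole charge, one minus that fraction should stay in starting material, target and isomer of the product. The theta run read 95.0 % at 4.00 d against 95.0 %, and the delta run 96.0 % at 6.00 d against 96.7 %.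

But one number was not enough, since it gave neither the split of that pool nor the end. The late readings of both runs together put isomer at 96.8 % of the pool and starting material at 2.11 %. In the theta run, isomer read 92 % at 4.00 d and 89 % at 6.00 d, a fall of 3 percentage points against a scatter of 1.5 points on each reading, while in the delta run it read 92 % at 5.00 d and 94 % at 6.00 d. These readings do not separate level rates from a one-way step, so I took level rates by 15 d as a choice, resting on the listed isomerisation being written both ways. My reckoning for the flask gave 92.0 % isomer and 98.0 % reacted.

The forecast, whose plateau “suggests a reversible isomerisation at equilibrium”, gave forward and back rates have come level, 98.2 % reacted and 92 % isomer.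

The flask gave forward and back rates have come level, 98.1 % reacted and 92.0 % isomer.

    starting material + protic impurity → quenched substrate (k = 14.0 L mol⁻¹ h⁻¹)
    starting material ⇌ target (K = 0.550, k = 0.130 h⁻¹)
    starting material + target ⇌ idle adduct, settled at all times (K = 6.20 L mol⁻¹)
    starting material ⇌ isomer of the product (K = 48.0, k = 0.0700 h⁻¹)
    2 starting material → homo dimer (k = 3.60 × 10⁻⁴ L mol⁻¹ h⁻¹)

Its quenched substrate stood at 5.00 % beside equivalents of 0.0500. The neighbour flask, charged with 0.015 M of protic impurity, had 0.125 equiv, and the same shares gave 84.7 % isomer and 98.2 % reacted. It gave 84.7 % isomer and 98.2 % reacted, with quenched substrate at 12.5 %.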